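The spiro δ-lactone (C7(=O)–O–C20–C10–C9–C8, ent-kaurane numbering) is the only link between ring A and the bicyclo[3.2.1]octane (rings C and D), so its two junction bonds, C20–O and C9–C10, are made in one convergent [4+2] annulation. An acridinium photocatalyst oxidises the ring-A diene C20=C10–C1=C2; the carboxylate of the β,γ-unsaturated bicyclic acid (C7 acid, C9=C11 alkene) captures C20, and the resulting C10 allyl radical closes 6-exo onto C9, setting the quaternary C10 and C9 before hydrogen-atom transfer to C11. The precursors are a resolved hydroxy keto acid and an (R)-dienyl silyl ether; the remaining C1=C2 alkene later becomes the enone.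

Key step: step 11

Conventions and assumptions
* Numbering (ent-kaurane): ring A = C1, C2, C3, C4 (CMe2), C5, C10; C6 = CH2OH; C7 = lactone C=O; C8 and C13 = bridgeheads; C9–C11–C12 = three-carbon bridge; C14 = one-carbon bridge; C15 (C=O)–C16 (CH–C17H3) = two-carbon bridge; C20 = OCH2. In the bicyclo[3.2.1]octene names, C1 = C8, C2 = C9, C3 = C11, C4 = C12, C5 = C13, C6 = C16, C7 = C15, C8 = C14. "Exo" is the face toward C14, "endo" the face toward the C9–C11–C12 bridge.
* Assumption (step 6): the (1S,5S,6R)-acid is taken to form the less soluble salt with cinchonidine or cinchonine; whichever alkaloid gives that salt is used.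
* Ligand (step 8): the enantiomer that gives (6S)-12 is meant.

Step 1
Reactants: 1 3-methoxybenzoic acid
Product: 2 3-methoxycyclohexa-2,5-diene-1-carboxylic acid (racemic)
Conditions: Li, NH3(l)/THF, −78 °C; NH4Cl; work-up at pH 5, 0 °C
Reagents that add atoms: none
Why: Birch reduction of a benzoate places the new hydrogens at C1 and C4 (ipso and para to the carboxylate), leaving the methoxy group on an enol ether carbon and the future C9=C11 alkene in place; the C1 stereocentre is erased in step 2.

Step 2
Reactants: 2 3-methoxycyclohexa-2,5-diene-1-carboxylic acid; 3 acrolein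
Product: 5 1-(1-hydroxyprop-2-en-1-yl)-5-oxocyclohex-2-ene-1-carboxylic acid (racemic diastereomer mixture), via enol ether hydroxy acid 4 (not isolated)
Conditions: LiN(i-Pr)2 (2.2 equiv), THF, −78 °C; acrolein, −78 °C; then 1 M HCl, THF, 0 °C
Reagents that add atoms: water O
Why: Aldol addition of the carboxylic acid dianion through its α-carbon, 1,2 to the enal, builds the quaternary carbon C8, and brief cold aqueous acid hydrolyses the methyl enol ether to the β,γ-unsaturated C13 ketone without conjugating the alkene; both C8/C15 diastereomers are used because C15 is oxidised in step 4 and the racemate is resolved in step 6.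

Step 3
Reactants: 5 1-(1-hydroxyprop-2-en-1-yl)-5-oxocyclohex-2-ene-1-carboxylic acid
Product: 6 (1RS,5RS)-5,7-dihydroxy-6-methylbicyclo[3.2.1]oct-2-ene-1-carboxylic acid (racemic; epimers at C6 and C7)
Conditions: SmI2 (4 equiv), HMPA, t-BuOH, THF, −78 → 0 °C
Reagents that add atoms: none
Why: SmI2-mediated ketyl–olefin radical cyclisation: the C13 ketyl adds 5-exo-trig to the internal vinyl carbon C16 of the axial side chain, closing ring D with the bridgehead tertiary alcohol (its configuration relative to C8 is forced by the one-carbon bridge), and the C17 radical is reduced and protonated to the methyl group; C15 and C16 are settled in steps 4 and 5.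

Step 4
Reactants: 6 (1RS,5RS)-5,7-dihydroxy-6-methylbicyclo[3.2.1]oct-2-ene-1-carboxylic acid
Product: 7 (1RS,5RS)-5-hydroxy-6-methyl-7-oxobicyclo[3.2.1]oct-2-ene-1-carboxylic acid (racemic; epimers at C6)
Conditions: Dess–Martin periodinane, CH2Cl2, 0 °C → rt
Reagents that add atoms: none
Why: Dess–Martin oxidation converts only the secondary C15 alcohol, and the resulting β-keto acid and β-ketol are stable in the bicycle because a bridgehead enol (needed for decarboxylation) is forbidden and the C13–C16 bond lies in the plane of the C15 carbonyl (no retro-aldol overlap).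

Step 5
Reactants: 7 (1RS,5RS)-5-hydroxy-6-methyl-7-oxobicyclo[3.2.1]oct-2-ene-1-carboxylic acid
Product: 8 (1RS,5RS,6SR)-5-hydroxy-6-methyl-7-oxobicyclo[3.2.1]oct-2-ene-1-carboxylic acid (racemic; methyl endo)
Conditions: LiN(i-Pr)2 (3.5 equiv), THF, −78 → −30 °C; AcOH, −78 °C
Reagents that add atoms: none
Why: Kinetic protonation of the C15/C16 enolate (formed as the trianion) from the open exo face places the methyl group endo, which is the target configuration at C16 and converges any C16 mixture from step 3.

Step 6
Reactants: 8 (1RS,5RS,6SR)-5-hydroxy-6-methyl-7-oxobicyclo[3.2.1]oct-2-ene-1-carboxylic acid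
Product: 9 (1S,5S,6R)-5-hydroxy-6-methyl-7-oxobicyclo[3.2.1]oct-2-ene-1-carboxylic acid
Conditions: cinchonidine or cinchonine (1 equiv, the one that gives the less soluble salt with 9), acetone/MeOH, fractional crystallisation, 5 °C; then 1 M HCl/EtOAc
Reagents that add atoms: none
Why: Classical resolution through diastereomeric cinchona alkaloid salts; the amine is protonated in the salt, so the kinetically set C16 centre is not exposed to free base.

Step 7
Reactants: 10 5,5-dimethylcyclohex-2-en-1-one
Product: 11 [(3,3-dimethylcyclohexa-1,5-dien-1-yl)oxy]trimethylsilane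
Conditions: LiN(i-Pr)2, THF, −78 °C; Me3SiCl
Reagents that add atoms: chlorotrimethylsilane C[Si](C)(C)Cl
Why: Kinetic deprotonation at the only α' position (next to the gem-dimethyl carbon) and O-silylation should give the cross-conjugated silyl dienol ether regiospecifically (silyl enol ether formation); no stereocentre is formed.

Step 8
Reactants: 11 [(3,3-dimethylcyclohexa-1,5-dien-1-yl)oxy]trimethylsilane
Product: 12 (6S)-6-(hydroxymethyl)-5,5-dimethylcyclohex-2-en-1-one
Conditions: aq. HCHO, Sc(OTf)3 (10 mol %), chiral 6,6'-bis(1-hydroxy-2,2-dimethylpropyl)-2,2'-bipyridine (12 mol %, the enantiomer that delivers (6S)-12), DME/H2O, −20 °C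
Reagents that add atoms: formaldehyde C=O
Why: Catalytic asymmetric Mukaiyama-type hydroxymethylation of a silicon enolate with aqueous formaldehyde; the chiral scandium–bipyridine complex differentiates the enolate faces and sets the CH–CH2OH stereocentre (future C5).

Step 9
Reactants: 12 (6S)-6-(hydroxymethyl)-5,5-dimethylcyclohex-2-en-1-one
Product: 13 (6S)-6-{[(tert-butyldimethylsilyl)oxy]methyl}-5,5-dimethylcyclohex-2-en-1-one
Conditions: TBSCl, imidazole, CH2Cl2, 0 °C → rt
Reagents that add atoms: tert-butyldimethylsilyl chloride CC(C)(C)[Si](C)(C)Cl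
Why: Standard silylation of the primary alcohol; the silyl ether keeps the hydroxyl from adding to the radical cation in step 11 and blocks retro-aldol loss of formaldehyde.

Step 10
Reactants: 13 (6S)-6-{[(tert-butyldimethylsilyl)oxy]methyl}-5,5-dimethylcyclohex-2-en-1-one
Product: 14 tert-butyl{[(1R)-6,6-dimethyl-2-methylidenecyclohex-3-en-1-yl]methoxy}dimethylsilane
Conditions: Ph3PCH3Br, KN(SiMe3)2, THF, 0 °C; then 13, −78 → 0 °C
Reagents that add atoms: methylenetriphenylphosphorane C=P(c1ccccc1)(c1ccccc1)c1ccccc1
Why: Wittig methylenation of the enone carbonyl (1,2-addition of the salt-free ylide) should give the s-trans exocyclic diene; the α-hydrogen on the stereocentre is shielded by the neighbouring quaternary carbon and low temperature limits enolisation.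

Step 11
Reactants: 9 (1S,5S,6R)-5-hydroxy-6-methyl-7-oxobicyclo[3.2.1]oct-2-ene-1-carboxylic acid; 14 tert-butyl{[(1R)-6,6-dimethyl-2-methylidenecyclohex-3-en-1-yl]methoxy}dimethylsilane (1.5 equiv)
Product: 15 6-(tert-butyldimethylsilyloxy)-13-hydroxy-15-oxo-6,7-seco-ent-kaur-1-en-7,20-olide (5R,8S,9S,10R,13S,16R)
Conditions: 9-mesityl-10-methylacridinium tetrafluoroborate (5 mol %), 2-phenylmalononitrile (0.3 equiv), 2,6-lutidine (0.2 equiv), CH2Cl2/(CF3)2CHOH 9:1, 450 nm LEDs, 25 °C
Reagents that add atoms: none
Why: Proposed new method: the excited acridinium oxidises the diene of 14 to its radical cation, the carboxylate of 9 adds to the unhindered terminus C20 (C20–O bond) to leave the C10–C1–C2 allyl radical, this radical attacks C9 of the β,γ-alkene (C9–C10 bond), and the C11 radical takes a hydrogen atom from 2-phenylmalononitrile, whose radical is reduced by the acridine radical so that both catalysts turn over. The closest known reaction type is the acridinium-catalysed polar radical crossover cycloaddition of alkenes with α,β-unsaturated acids to γ-butyrolactones (and the related anti-Markovnikov hydroacyloxylation of alkenes); new here are the diene as radical-cation partner, a β,γ-unsaturated acid and hence a δ-lactone. The δ-lactone is the only ring closed, in the 6-exo-trig mode through the s-cis ester rotamer. C10 is controlled by C5, because allylic strain with C20 holds the CH2OTBS group pseudo-axial so that C9 bonds to the opposite face (cis to C20), and C9 is controlled by the bicycle, because attack on the exo face is staggered with the C8–C15 bond and avoids the endo methyl on C16. The step needs carboxylate capture at C20 rather than C2, closure through C10 rather than C2, and closure faster than hydrogen transfer to the allyl radical; sterics and the more substituted allyl radical should secure the first, the six- versus eight-membered ring the second, and the slow substoichiometric hydrogen donor, the Thorpe–Ingold effect of quaternary C8 and the polar co-solvent (which raises the share of the s-cis rotamer) the third.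

Step 12
Reactants: 15 6-(tert-butyldimethylsilyloxy)-13-hydroxy-15-oxo-6,7-seco-ent-kaur-1-en-7,20-olide
Product: 17 6-(tert-butyldimethylsilyloxy)-13-hydroxy-1,15-dioxo-6,7-seco-ent-kaur-2-en-7,20-olide (5R,8S,9S,10S,13S,16R), via C1 hydroperoxide 16 (not isolated)
Conditions: O2, 5,10,15,20-tetraphenylporphyrin (cat.), visible light, CCl4, 0 °C; then Ac2O, pyridine, 0 °C → rt
Reagents that add atoms: dioxygen O=O
Why: Schenck ene reaction of singlet oxygen followed by Kornblum–DeLaMare-type dehydration: oxygen can bond only to C1 because the sole allylic hydrogens are on C3 (C10 is quaternary), which gives the C1 hydroperoxide with the alkene shifted to C2=C3, and acetic anhydride/pyridine converts it into the enone; no stereocentre is formed and the weak base leaves C16 untouched.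

Step 13
Reactants: 17 6-(tert-butyldimethylsilyloxy)-13-hydroxy-1,15-dioxo-6,7-seco-ent-kaur-2-en-7,20-olide
Product: 18 6,13-dihydroxy-1,15-dioxo-6,7-seco-ent-kaur-2-en-7,20-olide (5R,8S,9S,10S,13S,16R; target CNP0533761.1)
Conditions: HF·pyridine, THF/pyridine, 0 °C → rt
Reagents that add atoms: none
Why: Fluoride-driven desilylation under slightly acidic conditions should free the C6 alcohol without touching the lactone, the enone, the β-ketol or the base-sensitive C16 centre.

Compound list
1 | 3-methoxybenzoic acid | COc1cccc(c1)C(=O)O | starting material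
2 | 3-methoxycyclohexa-2,5-diene-1-carboxylic acid (racemic) | COC1=CC(C(=O)O)C=CC1 | intermediate
3 | acrolein (prop-2-enal) | C=CC=O | starting material
4 | 1-(1-hydroxyprop-2-en-1-yl)-3-methoxycyclohexa-2,5-diene-1-carboxylic acid (diastereomer mixture; not isolated) | COC1=CC(C(O)C=C)(C(=O)O)C=CC1 | intermediate
5 | 1-(1-hydroxyprop-2-en-1-yl)-5-oxocyclohex-2-ene-1-carboxylic acid (racemic diastereomer mixture) | O=C1CC=CC(C(O)C=C)(C(=O)O)C1 | intermediate
6 | (1RS,5RS)-5,7-dihydroxy-6-methylbicyclo[3.2.1]oct-2-ene-1-carboxylic acid (racemic; epimers at C6 and C7; one enantiomer drawn) | CC1C(O)[C@]2(C(=O)O)C[C@@]1(O)CC=C2 | intermediate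
7 | (1RS,5RS)-5-hydroxy-6-methyl-7-oxobicyclo[3.2.1]oct-2-ene-1-carboxylic acid (racemic; epimers at C6; one enantiomer drawn) | CC1C(=O)[C@]2(C(=O)O)C[C@@]1(O)CC=C2 | intermediate
8 | (1RS,5RS,6SR)-5-hydroxy-6-methyl-7-oxobicyclo[3.2.1]oct-2-ene-1-carboxylic acid (racemic; methyl endo, syn to the C2–C4 bridge; the 1S,5S,6R enantiomer is drawn) | C[C@H]1C(=O)[C@]2(C(=O)O)C[C@@]1(O)CC=C2 | intermediate
9 | (1S,5S,6R)-5-hydroxy-6-methyl-7-oxobicyclo[3.2.1]oct-2-ene-1-carboxylic acid (single enantiomer) | C[C@H]1C(=O)[C@]2(C(=O)O)C[C@@]1(O)CC=C2 | intermediate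
10 | 5,5-dimethylcyclohex-2-en-1-one | O=C1C=CCC(C)(C)C1 | starting material
11 | [(3,3-dimethylcyclohexa-1,5-dien-1-yl)oxy]trimethylsilane | C[Si](C)(C)OC1=CC(C)(C)CC=C1 | intermediate
12 | (6S)-6-(hydroxymethyl)-5,5-dimethylcyclohex-2-en-1-one | O=C1C=CCC(C)(C)[C@H]1CO | intermediate
13 | (6S)-6-{[(tert-butyldimethylsilyl)oxy]methyl}-5,5-dimethylcyclohex-2-en-1-one | O=C1C=CCC(C)(C)[C@H]1CO[Si](C)(C)C(C)(C)C | intermediate
14 | tert-butyl{[(1R)-6,6-dimethyl-2-methylidenecyclohex-3-en-1-yl]methoxy}dimethylsilane | C=C1C=CCC(C)(C)[C@H]1CO[Si](C)(C)C(C)(C)C | intermediate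
15 | 6-(tert-butyldimethylsilyloxy)-13-hydroxy-15-oxo-6,7-seco-ent-kaur-1-en-7,20-olide (5R,8S,9S,10R,13S,16R) | C[C@H]1C(=O)[C@]23C[C@@]1(O)CC[C@H]2[C@]1(COC3=O)C=CCC(C)(C)[C@H]1CO[Si](C)(C)C(C)(C)C | intermediate
16 | 1-hydroperoxy-2-ene derivative of 15 (C1 epimers; not isolated) | C[C@H]1C(=O)[C@]23C[C@@]1(O)CC[C@H]2[C@]1(COC3=O)C(OO)C=CC(C)(C)[C@H]1CO[Si](C)(C)C(C)(C)C | intermediate
17 | 6-(tert-butyldimethylsilyloxy)-13-hydroxy-1,15-dioxo-6,7-seco-ent-kaur-2-en-7,20-olide (5R,8S,9S,10S,13S,16R) | C[C@H]1C(=O)[C@]23C[C@@]1(O)CC[C@H]2[C@]1(COC3=O)C(=O)C=CC(C)(C)[C@H]1CO[Si](C)(C)C(C)(C)C | intermediate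
18 | 6,13-dihydroxy-1,15-dioxo-6,7-seco-ent-kaur-2-en-7,20-olide (5R,8S,9S,10S,13S,16R; CNP0533761.1) | C[C@H]1C(=O)[C@]23C[C@@]1(O)CC[C@H]2[C@]1(COC3=O)C(=O)C=CC(C)(C)[C@H]1CO | target

Total step count: 13. Longest linear sequence: 9 steps (steps 1–6, then 11–13); the ring-A branch is steps 7–10.

Steps most likely to fail

Step 11. Ring closure has to pass through the minor s-cis ester rotamer and involves a stabilised allyl radical attacking an unactivated alkene. Hydrogen transfer to the allyl radical (simple hydroacyloxylation of the diene) or diene dimerisation may therefore outrun cyclisation. The fallback makes the two bonds one after the other by known chemistry, setting out from 14 and 9 and coming back at 15. Bromine (1 equiv, CH2Cl2, −78 → 0 °C) should add 1,4 to the diene of 14 to give tert-butyl{[(1R)-4-bromo-2-(bromomethyl)-6,6-dimethylcyclohex-2-en-1-yl]methoxy}dimethylsilane F1. The caesium salt of 9 (Cs2CO3, DMF, 0 °C) should displace the primary allylic bromide to give the allyl ester of 9 with the 4-bromocyclohexenylmethyl unit F2, which carries the C20–O bond. Bu3SnH with azobisisobutyronitrile, added slowly at high dilution in refluxing benzene, should generate the same C10–C1–C2 allyl radical from the secondary allylic bromide; 6-exo closure onto C9 and reduction at C11 then give 15.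

Step 12. The ene reaction of singlet oxygen with a hindered cis-disubstituted ring alkene is slow, so sensitiser bleaching and unselective oxidation may take over before conversion is complete. The fallback sets out from 15 and comes back at 17. mCPBA (NaHCO3, CH2Cl2, 0 °C) should give the 1,2-epoxide of 15 F3. Phenylselenide (PhSeSePh premixed with NaBH4, EtOH) should open it at the less hindered C2 to give the 1-hydroxy-2-(phenylselanyl) derivative F4. Oxidation with H2O2 and selenoxide syn-elimination toward C3 should give the 1-hydroxy-2-ene allylic alcohol F5, which Dess–Martin periodinane oxidises to 17.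

Step 3. Reduction of the ketyl to the secondary alcohol or pinacol coupling may outrun the bridging 5-exo closure, since the free acid is an internal proton source. The fallback inverts the roles of the two partners and makes no new compound, setting out from 5 and coming back at 6. Fe(acac)3 and PhSiH3 in EtOH at 60 °C should transfer a hydrogen atom to the terminal vinyl carbon C17; the C16 alkyl radical then adds to the C13 ketone carbonyl, and the alkoxy radical is reduced to the tertiary alcohol.

Further compounds
F1 | step 11 | tert-butyl{[(1R)-4-bromo-2-(bromomethyl)-6,6-dimethylcyclohex-2-en-1-yl]methoxy}dimethylsilane (C4 epimers) | BrCC1=CC(Br)CC(C)(C)[C@H]1CO[Si](C)(C)C(C)(C)C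
F2 | step 11 | allyl ester of 9 with the 4-bromocyclohexenylmethyl unit | C[C@H]1C(=O)[C@]2(C(=O)OCC3=CC(Br)CC(C)(C)[C@H]3CO[Si](C)(C)C(C)(C)C)C[C@@]1(O)CC=C2
F3 | step 12 | 1,2-epoxide of 15 | C[C@H]1C(=O)[C@]23C[C@@]1(O)CC[C@H]2[C@]1(COC3=O)C2OC2CC(C)(C)[C@H]1CO[Si](C)(C)C(C)(C)C
F4 | step 12 | 1-hydroxy-2-(phenylselanyl) derivative of 15 | C[C@H]1C(=O)[C@]23C[C@@]1(O)CC[C@H]2[C@]1(COC3=O)C(O)C([Se]c2ccccc2)CC(C)(C)[C@H]1CO[Si](C)(C)C(C)(C)C
F5 | step 12 | 1-hydroxy-2-ene allylic alcohol | C[C@H]1C(=O)[C@]23C[C@@]1(O)CC[C@H]2[C@]1(COC3=O)C(O)C=CC(C)(C)[C@H]1CO[Si](C)(C)C(C)(C)C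
F0 | step 3 | none | none
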